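**Plan**
1. Retrosynthesis: remove the two O-benzyl groups and the O3 hexanoyl ester, cut the C3–C4 bond of ring C (benzoin transform) to a dialdehyde, then cut the O1–C2 ether bond to a dibenzylated phloroglucinaldehyde and methyl 2-bromo-2-phenylacetate.
2. Forward: ring A is bought. Selective O-benzylation, O1–C2 etherification, and reduction then re-oxidation of both carbonyl carbons give the dialdehyde. Ring C then closes by C3–C4 bond formation, and acylation and hydrogenolysis finish.
3. Enabling feature: C4 (ketone) and C3 (carbinol) of ring C are both carbonyl-derived carbons, and C2, which before closure carries phenyl, aryloxy and a formyl group, epimerises readily through its enol.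
4. Stereochemistry: C3 is set by a chiral triazolylidene in the ring closure and C2 by dynamic kinetic resolution of the racemising aldehyde in the same step, giving the trans (2R,3R) ketol. Later steps touch neither centre.

Key step: step 5

Assumption: the target is the (2R,3R)-trans isomer (flavanone numbering O1, C2, C3, C4, C4a, C5–C8, C8a); the sense of induction of the aminoindanol-derived triazolium salt on this substrate cannot be assigned in advance, so of its two equally available enantiomers the one that delivers the (2R,3R) series is chosen by trial.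

**Step 1**
Reactants: 1 2,4,6-trihydroxybenzaldehyde; 2 benzyl bromide
Product: 3 2,4-bis(benzyloxy)-6-hydroxybenzaldehyde
Conditions: BnBr (2.05 equiv in all), K2CO3 (2.2 equiv), DMF, 0 °C to rt
Reagents that add atoms: benzyl bromide, BrCc1ccccc1 (the second equivalent, which supplies the second benzyl group)
Why: Twofold Williamson etherification should take the most acidic para hydroxyl and then one ortho hydroxyl, while the other ortho hydroxyl, held in a hydrogen bond to the formyl oxygen, stays free when the bromide is limited to two equivalents.

**Step 2**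
Reactants: 3 2,4-bis(benzyloxy)-6-hydroxybenzaldehyde; 4 methyl 2-bromo-2-phenylacetate (racemic)
Product: 5 methyl 2-[3,5-bis(benzyloxy)-2-formylphenoxy]-2-phenylacetate (racemic)
Conditions: K2CO3 (1.5 equiv), DMF, rt
Reagents that add atoms: none
Why: Williamson etherification in which the weakly nucleophilic, hydrogen-bonded phenoxide meets a highly reactive benzylic α-bromo ester in an SN2 displacement, with room temperature keeping the adduct from aldol closure onto the ortho formyl group; the new centre is racemic and is corrected in step 5.

**Step 3**
Reactants: 5 methyl 2-[3,5-bis(benzyloxy)-2-formylphenoxy]-2-phenylacetate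
Product: 6 2-[3,5-bis(benzyloxy)-2-(hydroxymethyl)phenoxy]-2-phenylethan-1-ol (racemic)
Conditions: LiAlH4, THF, 0 °C; aqueous NaOH work-up
Reagents that add atoms: none
Why: Hydride reduction with LiAlH4 takes both the methyl ester and the aryl aldehyde to primary alcohols and leaves the benzyl and aryl ethers untouched, and the basic work-up protects the acid-labile trialkoxybenzyl alcohol.

**Step 4**
Reactants: 6 2-[3,5-bis(benzyloxy)-2-(hydroxymethyl)phenoxy]-2-phenylethan-1-ol
Product: 7 2,4-bis(benzyloxy)-6-(2-oxo-1-phenylethoxy)benzaldehyde (racemic)
Conditions: Dess–Martin periodinane (2.4 equiv), NaHCO3, CH2Cl2, 0 °C to rt; crude product used at once without chromatography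
Reagents that add atoms: none
Why: Dess–Martin oxidation converts both primary alcohols to aldehydes under buffered, non-aqueous conditions without over-oxidation, and the buffer keeps acetic acid from ionising the electron-rich benzylic alcohol.

**Step 5**
Reactants: 7 2,4-bis(benzyloxy)-6-(2-oxo-1-phenylethoxy)benzaldehyde
Product: 8 (2R,3R)-5,7-bis(benzyloxy)-3-hydroxy-2-phenylchroman-4-one (5,7-di-O-benzylpinobanksin)
Conditions: cis-2-(pentafluorophenyl)-5a,10b-dihydro-4H,6H-indeno[2,1-b][1,2,4]triazolo[4,3-d][1,4]oxazin-2-ium tetrafluoroborate (15 mol%) of the handedness that delivers (2R,3R)-8, iPr2NEt (15 mol%), degassed toluene (0.05 M), 0 °C to rt, argon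
Reagents that add atoms: none
Why: Proposed new method: the triazolylidene freed by the amine adds reversibly to the aryl aldehyde of 7, proton transfer gives the Breslow intermediate, and its nucleophilic carbon (future C4) attacks the side-chain aldehyde carbon (future C3) in a 6-exo-trig closure of ring C, after which loss of the carbene leaves the C4 ketone and the C3 carbinol. The closest known reaction types are the carbene-catalysed intramolecular crossed aldehyde–ketone benzoin that gives 3-hydroxychroman-4-ones and the intramolecular benzoin closure of aliphatic dialdehydes; an aryl aldehyde closing onto an α-aryloxy aldehyde with dynamic resolution is not established. C3 is set by the catalyst, whose indane wall leaves one face of the acyl anion equivalent open so that the acceptor carbonyl is attacked on a single face, and C2 is set by dynamic kinetic resolution, because the α-phenyl-α-aryloxy aldehyde epimerises through its enol under the amine faster than it cyclises and only the enantiomer that can place phenyl equatorial in the chair-like transition state reacts, which leads to the 2,3-trans (2R,3R) ketol. The step needs the aryl aldehyde as donor although the aliphatic aldehyde is the more accessible site; this is secured by reversibility, since carbene addition and benzoin formation can both revert, the regioisomeric 4-hydroxy-3-ketone can return by retro-benzoin, and the chromanone, a ketone conjugated to the trialkoxyarene, is the thermodynamic sink. The electron-poor N-pentafluorophenyl triazolium class is chosen because it favours benzoin over expulsion of the aryloxide from a Breslow intermediate formed at the aliphatic aldehyde, and the weak base, low temperature and exclusion of air limit aldol closure, C3 epimerisation through the enediol and oxidation to the flavonol.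

**Step 6**
Reactants: 8 (2R,3R)-5,7-bis(benzyloxy)-3-hydroxy-2-phenylchroman-4-one; 9 hexanoyl chloride
Product: 10 (2R,3R)-5,7-bis(benzyloxy)-4-oxo-2-phenylchroman-3-yl hexanoate
Conditions: hexanoyl chloride (1.3 equiv), pyridine, 4-(dimethylamino)pyridine (5 mol%), CH2Cl2, 0 °C
Reagents that add atoms: none
Why: Nucleophilic acyl substitution (4-(dimethylamino)pyridine-catalysed O-acylation) of the secondary alcohol under weakly basic conditions at low temperature, which should epimerise neither C2 nor C3.

**Step 7**
Reactants: 10 (2R,3R)-5,7-bis(benzyloxy)-4-oxo-2-phenylchroman-3-yl hexanoate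
Product: 11 (2R,3R)-5,7-dihydroxy-4-oxo-2-phenylchroman-3-yl hexanoate
Conditions: H2 (1 atm), 10% Pd/C, EtOAc, rt
Reagents that add atoms: none
Why: Heterogeneous hydrogenolysis of the two aryl benzyl ethers over Pd/C, a standard deprotection in the flavanone series that under neutral conditions at ambient pressure should spare the cyclic benzylic C2–O1 ether, the ketone and the ester.

**Compound list**
1 | 2,4,6-trihydroxybenzaldehyde | O=Cc1c(O)cc(O)cc1O | starting material
2 | benzyl bromide | BrCc1ccccc1 | starting material
3 | 2,4-bis(benzyloxy)-6-hydroxybenzaldehyde | O=Cc1c(O)cc(OCc2ccccc2)cc1OCc1ccccc1 | intermediate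
4 | methyl 2-bromo-2-phenylacetate (racemic) | COC(=O)C(Br)c1ccccc1 | starting material
5 | methyl 2-[3,5-bis(benzyloxy)-2-formylphenoxy]-2-phenylacetate (racemic) | COC(=O)C(Oc1cc(OCc2ccccc2)cc(OCc2ccccc2)c1C=O)c1ccccc1 | intermediate
6 | 2-[3,5-bis(benzyloxy)-2-(hydroxymethyl)phenoxy]-2-phenylethan-1-ol (racemic) | OCC(Oc1cc(OCc2ccccc2)cc(OCc2ccccc2)c1CO)c1ccccc1 | intermediate
7 | 2,4-bis(benzyloxy)-6-(2-oxo-1-phenylethoxy)benzaldehyde (racemic) | O=CC(Oc1cc(OCc2ccccc2)cc(OCc2ccccc2)c1C=O)c1ccccc1 | intermediate
8 | (2R,3R)-5,7-bis(benzyloxy)-3-hydroxy-2-phenylchroman-4-one | O[C@H]1C(=O)c2c(OCc3ccccc3)cc(OCc3ccccc3)cc2O[C@@H]1c1ccccc1 | intermediate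
9 | hexanoyl chloride | CCCCCC(=O)Cl | starting material
10 | (2R,3R)-5,7-bis(benzyloxy)-4-oxo-2-phenylchroman-3-yl hexanoate | CCCCCC(=O)O[C@H]1C(=O)c2c(OCc3ccccc3)cc(OCc3ccccc3)cc2O[C@@H]1c1ccccc1 | intermediate
11 | (2R,3R)-5,7-dihydroxy-4-oxo-2-phenylchroman-3-yl hexanoate | CCCCCC(=O)O[C@H]1C(=O)c2c(O)cc(O)cc2O[C@@H]1c1ccccc1 | target

Total step count: 7. Longest linear sequence: 7 steps (1 to 11).

**Steps most likely to fail**

Step 5 (new method). Several processes may defeat it:
- The carbene may add preferentially at the less hindered aliphatic aldehyde and expel the aryloxide irreversibly from that Breslow intermediate.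
- Addition to the di-ortho-substituted, electron-rich aryl aldehyde may be too slow.
- Base-mediated aldol closure of the enolisable aldehyde onto the aryl aldehyde may drain material.
- Discrimination between the C2 enantiomers may be poor, or the ketol may epimerise at C3 through the enediol, so that enantiopurity erodes.

The fallback uses known chemistry, sets out from phenol 3 and returns at ketol 8. Protection with chloromethyl methyl ether and iPr2NEt in CH2Cl2 should give 2,4-bis(benzyloxy)-6-(methoxymethoxy)benzaldehyde F1. Addition of (E)-2-phenylvinylmagnesium bromide in THF should give racemic (E)-1-[2,4-bis(benzyloxy)-6-(methoxymethoxy)phenyl]-3-phenylprop-2-en-1-ol F2. Oxidation with MnO2 in CH2Cl2 should give the chalcone (E)-1-[2,4-bis(benzyloxy)-6-(methoxymethoxy)phenyl]-3-phenylprop-2-en-1-one F3. Julia–Colonna epoxidation (poly-L-leucine, urea–hydrogen peroxide, 1,8-diazabicyclo[5.4.0]undec-7-ene, THF) should give [2,4-bis(benzyloxy)-6-(methoxymethoxy)phenyl][(2R,3S)-3-phenyloxiran-2-yl]methanone F4. HCl in MeOH/THF with gentle warming should then remove the acetal, and the freed phenol should open the epoxide at the benzylic carbon with inversion (6-endo) to give trans ketol 8. The ketone-bearing epoxide carbon becomes C3 with retention and the benzylic carbon becomes C2 with inversion, hence (2R,3R).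

Step 4. The double oxidation may stall at a hydroxy aldehyde, divert through a lactol to a lactone, or ionise the trialkoxybenzyl alcohol. The α-aryloxy aldehyde may also hydrate or decompose on handling.

The fallback sets out from phenol 3 and returns at dialdehyde 7, never reducing the aryl aldehyde. Racemic 2-[(tert-butyldimethylsilyl)oxy]-1-phenylethan-1-ol F5 would be made by monosilylation of 1-phenylethane-1,2-diol with tert-butyldimethylsilyl chloride and imidazole. Mitsunobu etherification of 3 with F5 (PPh3, diisopropyl azodicarboxylate, THF) should give 2,4-bis(benzyloxy)-6-{2-[(tert-butyldimethylsilyl)oxy]-1-phenylethoxy}benzaldehyde F6. Bu4NF buffered with acetic acid in THF should give 2,4-bis(benzyloxy)-6-(2-hydroxy-1-phenylethoxy)benzaldehyde F7. A single Dess–Martin oxidation of the one primary alcohol, buffered with NaHCO3, should then give 7.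

Step 1. Alkylation may run on to the tribenzyl ether, attack carbon of the phloroglucinol nucleus, or stop at mixtures of mono- and di-ethers.

The fallback sets out from 1 and returns at 3. Exhaustive benzylation with benzyl bromide 2 (3.5 equiv) and K2CO3 in DMF at 60 °C should give 2,4,6-tris(benzyloxy)benzaldehyde F8. MgBr2·OEt2 in toluene/Et2O at reflux should then remove one benzyl group ortho to the carbonyl through a magnesium chelate and deliver 3 after aqueous work-up.

**Further compounds**
F1 | step 5 | 2,4-bis(benzyloxy)-6-(methoxymethoxy)benzaldehyde | COCOc1cc(OCc2ccccc2)cc(OCc2ccccc2)c1C=O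
F2 | step 5 | (E)-1-[2,4-bis(benzyloxy)-6-(methoxymethoxy)phenyl]-3-phenylprop-2-en-1-ol (racemic) | COCOc1cc(OCc2ccccc2)cc(OCc2ccccc2)c1C(O)/C=C/c1ccccc1
F3 | step 5 | (E)-1-[2,4-bis(benzyloxy)-6-(methoxymethoxy)phenyl]-3-phenylprop-2-en-1-one | COCOc1cc(OCc2ccccc2)cc(OCc2ccccc2)c1C(=O)/C=C/c1ccccc1
F4 | step 5 | [2,4-bis(benzyloxy)-6-(methoxymethoxy)phenyl][(2R,3S)-3-phenyloxiran-2-yl]methanone | COCOc1cc(OCc2ccccc2)cc(OCc2ccccc2)c1C(=O)[C@@H]1O[C@H]1c1ccccc1
F5 | step 4 | 2-[(tert-butyldimethylsilyl)oxy]-1-phenylethan-1-ol (racemic) | CC(C)(C)[Si](C)(C)OCC(O)c1ccccc1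
F6 | step 4 | 2,4-bis(benzyloxy)-6-{2-[(tert-butyldimethylsilyl)oxy]-1-phenylethoxy}benzaldehyde (racemic) | CC(C)(C)[Si](C)(C)OCC(Oc1cc(OCc2ccccc2)cc(OCc2ccccc2)c1C=O)c1ccccc1
F7 | step 4 | 2,4-bis(benzyloxy)-6-(2-hydroxy-1-phenylethoxy)benzaldehyde (racemic) | OCC(Oc1cc(OCc2ccccc2)cc(OCc2ccccc2)c1C=O)c1ccccc1
F8 | step 1 | 2,4,6-tris(benzyloxy)benzaldehyde | O=Cc1c(OCc2ccccc2)cc(OCc2ccccc2)cc1OCc1ccccc1
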